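**Plan**

- Retrosynthesis: the isopropenyl C=CH2 next to the stereocentre is cut back to an acetyl C=O (Wittig). The ArCH2–C(aryl) bond is then cut as a conjugate addition of the arene to an α-methylene ketone, followed by the aryl–alkenyl bond (Suzuki), the O–CH3 bond and the aryl–C(=O) bond (Houben–Hoesch), down to phloroglucinol.
- Enabling feature: C-5 of the phloroglucinol ring of the benzophenone is the only ring CH. It is flanked by C-4–OMe and C-6–OH and lies para to C-2–OH, so it is an enol carbon and a carbon nucleophile. The side-chain CH2 and CH are β and α to the isopropenyl carbon, which is a masked ketone carbon.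
- Forward, arene: phloroglucinol → benzophenone → 4-O-methyl ether (mirror-symmetric, C-3 and C-5 equivalent) → mono-iodide → (E)-alkenyl arene.
- Forward, side chain: ethyl acetoacetate → alkylation → decarboxylative Mannich methylenation to the α-methylene ketone; the two halves are then joined and the ketone is methylenated.
- Stereochemistry: the single stereocentre (R) is set in the joining step by catalyst-controlled protonation of an enamine. The E alkene comes from syn-hydroboration of an alkyne and is retained in the coupling. No protecting groups are used.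

Key step: step 8

Assumption: the diamine enantiomer can be chosen to deliver the (R)-ketone, by analogy with related enamine protonations; the sense is to be confirmed on the first run, and both enantiomers of the diamine are available from tert-leucine.

**Route**

Step 1
Reactants: 1 phloroglucinol; 2 3-hydroxybenzonitrile
Product: 4 (3-hydroxyphenyl)(2,4,6-trihydroxyphenyl)methanone, via ketiminium chloride 3 (not isolated)
Conditions: ZnCl2, HCl (g), Et2O, 0 °C; then H2O, reflux
Reagents that add atoms: water, O
Why: Houben–Hoesch acylation, in which the HCl/ZnCl2-activated nitrile acylates the symmetric, highly nucleophilic phloroglucinol only once because the ketiminium salt 3 precipitates and is deactivated, and hot water then hydrolyses C=NH2+ to C=O.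

Step 2
Reactants: 4 (3-hydroxyphenyl)(2,4,6-trihydroxyphenyl)methanone
Product: 5 (2,6-dihydroxy-4-methoxyphenyl)(3-hydroxyphenyl)methanone
Conditions: Me2SO4 (1.0 equiv), K2CO3 (1.0 equiv), acetone, rt
Reagents that add atoms: dimethyl sulfate, COS(=O)(=O)OC
Why: Williamson ether synthesis under limiting base, in which the 4-OH para to the carbonyl is the most acidic hydroxyl (a vinylogous acid), the 2- and 6-OH are hindered and hydrogen-bonded to C=O and the 3'-OH is a less acidic simple phenol, so the monoanion should be methylated at O-4.

Step 3
Reactants: 5 (2,6-dihydroxy-4-methoxyphenyl)(3-hydroxyphenyl)methanone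
Product: 6 (2,6-dihydroxy-3-iodo-4-methoxyphenyl)(3-hydroxyphenyl)methanone
Conditions: NIS (1.0 equiv), DMF, −20 → 0 °C, dark
Reagents that add atoms: N-iodosuccinimide, O=C1CCC(=O)N1I
Why: electrophilic aromatic iodination, in which C-3 and C-5 of 5 are equivalent by the mirror plane through the carbonyl and OMe carbons so that one equivalent of I+ should give a single mono-iodide, while the hydroxybenzoyl ring is deactivated by its carbonyl.

Step 4
Reactants: 7 3-methylbut-1-yne
Product: 8 (E)-4,4,5,5-tetramethyl-2-(3-methylbut-1-en-1-yl)-1,3,2-dioxaborolane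
Conditions: HBpin, Cp2Zr(H)Cl (5 mol %), Et3N (10 mol %), neat, sealed tube, 60 °C
Reagents that add atoms: pinacolborane, CC1(C)OBOC1(C)C
Why: zirconium-catalysed hydroboration of a terminal alkyne, in which syn addition of H–B with boron at the terminal carbon fixes the E geometry.

Step 5
Reactants: 6 (2,6-dihydroxy-3-iodo-4-methoxyphenyl)(3-hydroxyphenyl)methanone; 8 (E)-4,4,5,5-tetramethyl-2-(3-methylbut-1-en-1-yl)-1,3,2-dioxaborolane
Product: 9 {2,6-dihydroxy-4-methoxy-3-[(E)-3-methylbut-1-en-1-yl]phenyl}(3-hydroxyphenyl)methanone
Conditions: Pd(OAc)2 (5 mol %), SPhos (10 mol %), K3PO4 (5 equiv), dioxane/H2O 5:1, degassed, 80 °C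
Reagents that add atoms: none
Why: Suzuki–Miyaura coupling, in which a bulky electron-rich biarylphosphine promotes oxidative addition into the hindered, electron-rich C–I bond, the free phenols are tolerated as phenoxides and the alkenyl group is transferred with retention of the E geometry.

Step 6
Reactants: 10 ethyl acetoacetate; 11 4-bromo-2-methylbut-1-ene
Product: 12 ethyl 2-acetyl-5-methylhex-5-enoate
Conditions: NaH (1.0 equiv), NaI (10 mol %), THF/DMF, 0 → 60 °C
Reagents that add atoms: none
Why: acetoacetic ester alkylation, an SN2 C-alkylation of the stabilised sodium enolate by the primary homoallylic bromide under iodide catalysis.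

Step 7
Reactants: 12 ethyl 2-acetyl-5-methylhex-5-enoate
Product: 15 6-methyl-3-methylidenehept-6-en-2-one, via potassium keto-carboxylate 13 (not isolated), via Mannich adduct 14 (not isolated)
Conditions: 1 M aq KOH, rt; then Et2NH·HCl, 37 % aq CH2O, pH 7, rt → 40 °C; used freshly
Reagents that add atoms: formaldehyde, C=O
Why: Mannich methylenation of a β-keto acid, in which cold dilute alkali saponifies the ester without retro-Claisen cleavage, the carboxylate 13 is aminomethylated at its α-carbon and the adduct 14 fragments with loss of CO2 and Et2NH, which places the methylene group only at C-3.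

Step 8
Reactants: 9 {2,6-dihydroxy-4-methoxy-3-[(E)-3-methylbut-1-en-1-yl]phenyl}(3-hydroxyphenyl)methanone; 15 6-methyl-3-methylidenehept-6-en-2-one
Product: 18 (3R)-3-({2,4-dihydroxy-3-(3-hydroxybenzoyl)-6-methoxy-5-[(E)-3-methylbut-1-en-1-yl]phenyl}methyl)-6-methylhept-6-en-2-one, via iminium triflate 16 (not isolated), via enamine 17 (not isolated)
Conditions: chiral N1,N1-diethyl-3,3-dimethylbutane-1,2-diamine·TfOH (20 mol %, the enantiomer that gives (R)-18), 15 (1.5 equiv), CHCl3, 0 °C → rt; pH 7 buffer work-up
Reagents that add atoms: none
Why: Proposed new method: the primary amine of the catalyst condenses with enone 15 to the iminium ion 16, whose CH2 terminus is attacked by the one unsubstituted carbon of the acylphloroglucinol ring of 9 (an enol carbon ortho to C–OH and C–OMe and para to the second C–OH), and rearomatisation leaves enamine 17, which the pendant Et2NH+ arm protonates at the α-carbon before hydrolysis releases 18 and the catalyst. The closest known reaction type is the primary-amine-catalysed Friedel–Crafts conjugate addition with enantioselective enamine protonation of indoles and α-substituted acroleins or vinyl ketones, supported by iminium-catalysed Friedel–Crafts additions of electron-rich phenols to enals and by Michael additions of acylphloroglucinols; what is new is a phenolic carbon nucleophile in the protonation manifold. No ring is closed, although 18 may rest in part as its cyclic hemiketal with the neighbouring OH, which reopens. The new stereocentre (R) is controlled by the catalyst alone, through intramolecular proton delivery from the ammonium arm to one face of the enamine, since the arene carries no stereocentre. The step needs site selectivity, C- over O-alkylation and face selectivity: the first is secured because the attacking carbon is the only free position of the phloroglucinol ring and the hydroxybenzoyl ring is deactivated by its carbonyl, the second because oxa-Michael addition is reversible while C-alkylation with rearomatisation is not, and the third by running at low temperature so that catalyst-bound proton delivery should outpace proton transfer from the neighbouring phenol.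

Step 9
Reactants: 18 (3R)-3-({2,4-dihydroxy-3-(3-hydroxybenzoyl)-6-methoxy-5-[(E)-3-methylbut-1-en-1-yl]phenyl}methyl)-6-methylhept-6-en-2-one
Product: 19 {2,6-dihydroxy-4-methoxy-3-[(E)-3-methylbut-1-en-1-yl]-5-[(2R)-5-methyl-2-(prop-1-en-2-yl)hex-5-en-1-yl]phenyl}(3-hydroxyphenyl)methanone
Conditions: Ph3PCH3Br (6 equiv), KOtBu (6 equiv), THF, 0 °C → rt; aq NH4Cl
Reagents that add atoms: methylenetriphenylphosphorane (made in the flask from methyltriphenylphosphonium bromide and KOtBu), C=P(c1ccccc1)(c1ccccc1)c1ccccc1
Why: Wittig methylenation, in which three equivalents of ylide convert the phenols into phenoxides and so make the diaryl C=O a hindered vinylogous carboxylate inert to the ylide, while the methyl ketone (in equilibrium with its hemiketal) should be methylenated at low temperature faster than its α-CH is enolised, so the stereocentre is kept.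

**Compound list**

1 | phloroglucinol | Oc1cc(O)cc(O)c1 | starting material
2 | 3-hydroxybenzonitrile | N#Cc1cccc(O)c1 | starting material
3 | (3-hydroxyphenyl)(2,4,6-trihydroxyphenyl)methaniminium chloride | Oc1cc(O)c(C(=[NH2+])c2cccc(O)c2)c(O)c1.[Cl-] | intermediate (not isolated)
4 | (3-hydroxyphenyl)(2,4,6-trihydroxyphenyl)methanone | Oc1cc(O)c(C(=O)c2cccc(O)c2)c(O)c1 | intermediate
5 | (2,6-dihydroxy-4-methoxyphenyl)(3-hydroxyphenyl)methanone | COc1cc(O)c(C(=O)c2cccc(O)c2)c(O)c1 | intermediate
6 | (2,6-dihydroxy-3-iodo-4-methoxyphenyl)(3-hydroxyphenyl)methanone | COc1cc(O)c(C(=O)c2cccc(O)c2)c(O)c1I | intermediate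
7 | 3-methylbut-1-yne | C#CC(C)C | starting material
8 | (E)-4,4,5,5-tetramethyl-2-(3-methylbut-1-en-1-yl)-1,3,2-dioxaborolane | CC(C)/C=C/B1OC(C)(C)C(C)(C)O1 | intermediate
9 | {2,6-dihydroxy-4-methoxy-3-[(E)-3-methylbut-1-en-1-yl]phenyl}(3-hydroxyphenyl)methanone | COc1cc(O)c(C(=O)c2cccc(O)c2)c(O)c1/C=C/C(C)C | intermediate
10 | ethyl acetoacetate | CCOC(=O)CC(C)=O | starting material
11 | 4-bromo-2-methylbut-1-ene | C=C(C)CCBr | starting material
12 | ethyl 2-acetyl-5-methylhex-5-enoate (racemic) | CCOC(=O)C(CCC(C)=C)C(C)=O | intermediate
13 | potassium 2-acetyl-5-methylhex-5-enoate | CC(=O)C(CCC(C)=C)C(=O)[O-].[K+] | intermediate (not isolated)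
14 | 2-acetyl-2-[(diethylamino)methyl]-5-methylhex-5-enoic acid | CCN(CC)CC(CCC(C)=C)(C(C)=O)C(=O)O | intermediate (not isolated)
15 | 6-methyl-3-methylidenehept-6-en-2-one | CC(=O)C(=C)CCC(C)=C | intermediate
16 | iminium triflate of 15 with the diamine catalyst (one enantiomer, written without stereodescriptors here and in 17), N-[1-(diethylamino)-3,3-dimethylbutan-2-yl]-6-methyl-3-methylidenehept-6-en-2-iminium triflate | C=C(CCC(C)=C)C(C)=[NH+]C(CN(CC)CC)C(C)(C)C.[O-]S(=O)(=O)C(F)(F)F | intermediate (not isolated)
17 | catalyst-bound enamine after C–C bond formation (enamine geometry not assigned, diethylammonium arm as triflate) | C=C(C)CCC(Cc1c(O)c(C(=O)c2cccc(O)c2)c(O)c(/C=C/C(C)C)c1OC)=C(C)NC(C[NH+](CC)CC)C(C)(C)C.[O-]S(=O)(=O)C(F)(F)F | intermediate (not isolated)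
18 | (3R)-3-({2,4-dihydroxy-3-(3-hydroxybenzoyl)-6-methoxy-5-[(E)-3-methylbut-1-en-1-yl]phenyl}methyl)-6-methylhept-6-en-2-one | C=C(C)CC[C@H](Cc1c(O)c(C(=O)c2cccc(O)c2)c(O)c(/C=C/C(C)C)c1OC)C(C)=O | intermediate
19 | {2,6-dihydroxy-4-methoxy-3-[(E)-3-methylbut-1-en-1-yl]-5-[(2R)-5-methyl-2-(prop-1-en-2-yl)hex-5-en-1-yl]phenyl}(3-hydroxyphenyl)methanone | C=C(C)CC[C@H](Cc1c(O)c(C(=O)c2cccc(O)c2)c(O)c(/C=C/C(C)C)c1OC)C(=C)C | target

**Step count**

Total step count: 9. Longest linear sequence: 6 (steps 1, 2, 3, 5, 8, 9).

**Steps most likely to fail**

1. Step 8 (Proposed new method). What may go wrong: low face selectivity in the proton transfer, because the neighbouring phenol or adventitious water may deliver the proton instead of the catalyst arm. The product may also racemise through reversible enolisation or through dehydration of its hemiketal to a cyclic enol ether. The C–C bond formation may be sluggish because the acyl group lowers the nucleophilicity of the arene, leaving the enone time to dimerise.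
Fallback (known chemistry, stereocontrol by resolution instead of catalysis): it sets out from 9 and 15. The conjugate addition is run without chiral control (Et3N in MeOH, the ordinary Michael addition of an acylphloroglucinol to an enone) to give the racemic ketone F1. Wittig methylenation as in step 9 gives the racemic target F2, in which the stereocentre can no longer epimerise. Preparative chromatography on a chiral stationary phase separates the enantiomers, and the route is rejoined at 19.

2. Step 9. What may go wrong: base-induced epimerisation of the stereocentre α to the ketone before the ylide adds, or stalled conversion because the tri-phenoxide salt precipitates or rests as the hemiketal alkoxide.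
Fallback (addition–elimination through a non-basic organocerium instead of an ylide): it sets out from 18. Me3SiCH2Li/CeCl3 in excess (THF, −78 °C) adds to the methyl ketone without enolisation, the phenols consuming three equivalents, to give the β-hydroxysilane F3. KH in THF at 0 °C → rt then effects the syn elimination of a Peterson olefination, and the route is rejoined at 19.

3. Step 5. What may go wrong: slow oxidative addition into the electron-rich, doubly ortho-substituted iodophenoxide, with protodeiodination back to 5 overtaking the coupling.
Fallback (protecting-group strategy that changes the electronic character of the halide): it sets out from 6. Peracetylation (Ac2O, pyridine, DMAP) gives the triacetate iodide F4, an electron-poorer aryl iodide that cannot form phenoxides. Anhydrous Suzuki–Miyaura coupling with 8 (Pd(dppf)Cl2, CsF, dioxane, 80 °C) gives the triacetate F5. K2CO3 in MeOH at rt removes the acetates, and the route is rejoined at 9.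

**Further compounds**

F1 | step 8 | rac-3-({2,4-dihydroxy-3-(3-hydroxybenzoyl)-6-methoxy-5-[(E)-3-methylbut-1-en-1-yl]phenyl}methyl)-6-methylhept-6-en-2-one | C=C(C)CCC(Cc1c(O)c(C(=O)c2cccc(O)c2)c(O)c(/C=C/C(C)C)c1OC)C(C)=O
F2 | step 8 | rac-{2,6-dihydroxy-4-methoxy-3-[(E)-3-methylbut-1-en-1-yl]-5-[5-methyl-2-(prop-1-en-2-yl)hex-5-en-1-yl]phenyl}(3-hydroxyphenyl)methanone | C=C(C)CCC(Cc1c(O)c(C(=O)c2cccc(O)c2)c(O)c(/C=C/C(C)C)c1OC)C(=C)C
F3 | step 9 | (3R)-3-({2,4-dihydroxy-3-(3-hydroxybenzoyl)-6-methoxy-5-[(E)-3-methylbut-1-en-1-yl]phenyl}methyl)-2,6-dimethyl-1-(trimethylsilyl)hept-6-en-2-ol (mixture of epimers at C-2) | C=C(C)CC[C@H](Cc1c(O)c(C(=O)c2cccc(O)c2)c(O)c(/C=C/C(C)C)c1OC)C(C)(O)C[Si](C)(C)C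
F4 | step 5 | 2-(3-acetoxybenzoyl)-4-iodo-5-methoxy-1,3-phenylene diacetate | COc1cc(OC(C)=O)c(C(=O)c2cccc(OC(C)=O)c2)c(OC(C)=O)c1I
F5 | step 5 | 2-(3-acetoxybenzoyl)-5-methoxy-4-[(E)-3-methylbut-1-en-1-yl]-1,3-phenylene diacetate | COc1cc(OC(C)=O)c(C(=O)c2cccc(OC(C)=O)c2)c(OC(C)=O)c1/C=C/C(C)C
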